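The numbers in the tables were generated by integration with made-up constants, and the scatter is random.

67% of the starting material is left after 30.0 min in Sunday's flask, against 53% in Friday's, and the charge is what separates them: 0.65 M against 0.21 M, with partner and free catalyst the same. The gap of 14 percentage points stands against a scatter of 1.5 points, so we take it as real.

in all of them: partner 1.29 M; free catalyst 0.49 mM

| charge | starting material | remark | time |
|---|---|---|---|
| Friday's | 0.21 M | run made earlier |  |
| Sunday's | 0.65 M | run made earlier |  |
| oak | 0.99 M |  | 1.0 h |
| elm | 2.0 M |  | 1.0 h |
| birch | 0.25 M |  | 1.0 h |
| cedar | 1.5 M |  | 1.0 h |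
| ash | 0.60 M |  | 1.0 h |

| run | time / min | target / % | starting material / % |
|---|---|---|---|
| Friday's | 2.50 | 6 | 94 |
| Friday's | 8.00 | 12 | 86 |
| Friday's | 15.0 | 29 | 73 |
| Friday's | 20.0 | 33 | 67 |
| Friday's | 30.0 | 47 | 53 |
| Sunday's | 6.00 | 7 | 92 |
| Sunday's | 12.0 | 15 | 84 |
| Sunday's | 20.0 | 28 | 76 |
| Sunday's | 25.0 | 30 | 71 |
| Sunday's | 30.0 | 35 | 67 |

(readings scatter by 1.5 percentage points)

- target is meant together with its idle complex
- steps under discussion: starting material + free catalyst <-> catalyst intermediate A; partner + catalyst intermediate A <-> catalyst intermediate B; catalyst intermediate B -> free catalyst + target; free catalyst + target <-> idle complex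

- ranking by amount of target, in percent of the starting material charged, from high to low, at 1.0 h (oak / elm / birch / cedar / ash)
- the amount of target, in percent of the starting material charged of the flask you put first, at 1.0 h
- the amount of target, in percent of the starting material charged of the flask you put last, at 1.0 h

We compare the two flasks by their apparent lifetime, the elapsed time divided by the natural logarithm of charged over left. The zero of our scale is the pseudo-first-order case, where the lifetime does not depend on the charge and the two lifetimes are equal. Ours are not: Sunday's flask reads 74.9 min, longer than the 47.3 min of Friday's flask. Both were charged with 0.49 mM of free catalyst, far less than the starting material, so it must turn over many times, and we read Sunday's larger charge as queuing for the same catalyst.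

Our own reckoning draws a straight line through these two readings, and it carries their scatter. Its intercept, the lifetime at vanishing charge, is 34.1 min. The doubling charge is the charge of starting material that adds that same amount of lifetime on the line: 0.542 M. A flask's lifetime is then the intercept multiplied by one plus its charge over the doubling charge. The lifetime rises with the charge, so the flasks rank by charge, lowest first. Birch gets 49.8 min and 70.0% of target. Elm, beyond the charges read, gets 160 min and 31.3%. Partner, the limiting reagent in elm, allows 64.5%, more than that figure, so this cap does not touch our estimate.

The forecast gives birch > ash > oak > cedar > elm, with 70% at the top and 31% at the bottom, and adds: “The high-charge extrapolation is the least certain.”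

The simulation gives birch > ash > oak > cedar > elm, with 69.9% and 30.6%.

    starting material + free catalyst ⇌ catalyst intermediate A (K = 2.80 M⁻¹, k = 1.20 M⁻¹ s⁻¹)
    partner + catalyst intermediate A ⇌ catalyst intermediate B (K = 10.0 M⁻¹, k = 1.20 M⁻¹ s⁻¹)
    catalyst intermediate B → free catalyst + target (k = 1.00 s⁻¹)
    free catalyst + target ⇌ idle complex (K = 20.0 M⁻¹, k = 6.50 × 10⁻⁴ M⁻¹ s⁻¹)

Elm's charge of 2.0 M stands above our doubling charge of 0.542 M, and birch's 0.25 M stands below it. At 1.00 h elm has 23.4% of its catalyst free, against 73.2% in birch, and elm still holds 69.4% of its starting material.

Take a further flask like elm but with 0.50 M of starting material. The doubling charge gives it a lifetime of 65.5 min and so 60.0% of target; the computed flask holds 60.7% of target.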